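If you have two settings to turn on this flask, the clock and the charge of starting material, this is what stands.

| flask | starting material | coupling partner | free catalyst | time |
|---|---|---|---|---|
| winter | 0.200 M | 0.500 M | 0.0100 M |  |
| spring | 0.300 M | 0.500 M | 0.0100 M |  |
| midnight | 0.410 M | 0.500 M | 0.0100 M | 56 min |

- winter run (time / min: [product] / M): 2.2: 0.006; 3.5: 0.004; 5.6: 0.010; 8.9: 0.018; 14: 0.024; 22: 0.031; 35: 0.038; 56: 0.041
- spring run (time / min: [product] / M): 2.2: 0.010; 3.5: 0.008; 5.6: 0.007; 8.9: 0.017; 14: 0.028; 22: 0.037; 35: 0.042; 56: 0.048

(scatter of a reading: 0.003 M)

- Overall: starting material + coupling partner -> product, with free catalyst as catalyst.
- Constant volume, constant temperature.
- The analysis sees a species whether free or bound.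
- "The second partner" is coupling partner.
- An order is taken over about fifteen percent of the charge, up and down.

* apparent order in [starting material] of the starting rate, round the charge of the winter run (the rate where two percent of its starting material have turned into product) (one fixed amount of product, the same in the runs compared)
* product in the midnight run at 56 min, as a share of the starting material charged
* which of these the readings show (the second partner kills the catalyst / an uncatalysed path runs beside / the second partner is lost by itself / the product ties up the catalyst)

Turn the clock first. In the winter run, going from 14 min to 56 min multiplies the time by 4.00, so a steady rate by hand gives that factor in product, but [product] reads 0.024 M and then 0.041 M. The curve levels off, so I treat it as an exponential approach to a plateau and take the last reading as the plateau. What I carry is the working time, the time a run needs to make its plateau amount at its starting rate (the time constant of the curve). The share reached at 14 min gives 15.9 min in the winter run and 16.0 min in the spring run.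

Now turn the charge, up 1.50 times from winter to spring. A rate in step with charge gives 0.0615 M in the spring run at 56 min, but it read 0.048 M, a ratio of 1.17, which is less than the charge ratio. The plateau is starting rate times working time, and the two working times read alike, so this ratio stands for the ratio of starting rates. My apparent order in [starting material], taken from these two scattered readings, is then 0.389. Scaling the spring reading by that order gives me 0.0542 M for the midnight run, or 13.2% of its charge. A working time that stays put when the charge changes looks to me like a coupling partner lost by itself.

The forecast gave an order of 0.4 (0.15 to 0.7), a midnight share of 13.2% (11.8% to 14.8%), and this verdict: the second partner is lost by itself. In its words: “The second partner decaying by itself fits best, though the two are not cleanly separated.”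

The simulation gives an order of 0.41, a midnight share of 12.4%, and the second partner is lost by itself. That share is below the forecast's value but inside its range.

    free catalyst + starting material → catalyst-substrate complex (4.392 L mol⁻¹ min⁻¹)
    catalyst-substrate complex + coupling partner → loaded catalyst (0.8580 L mol⁻¹ min⁻¹)
    loaded catalyst → product + free catalyst (11.52 min⁻¹)
    coupling partner → lost reagent (0.06300 min⁻¹)

The midnight run is held down because coupling partner turns into lost reagent: the midnight run without that step gives 37.7% at 56 min, against 12.4% with it. The working time reads this second flask by hand. In the midnight run, 56 min is 3.52 working times, and holding the starting rate that long multiplies 12.4% up to 43.7%, while the same run with the loss of coupling partner taken away reaches 37.7%.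

All runs come from a simulation with constants of no real substance; the scatter is artificial.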